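**Retrosynthetic overview**
1. The geranyl ether is made last by alkylating O5 of a 3,5,7-triol; O7 is hydrogen-bonded to the 8-acetyl group, and O5 is carried as a benzyl ether until then.
2. The C3–OH comes from a C3–B bond by oxidation with retention; ring B (the pyran) and that C3–B stereocentre come from one [4+2] cycloaddition that makes the C4–C3 and O1–C2 bonds together.
3. The partners are an ortho-quinone methide of ring A (oxadiene C4=C4a–C8a=O1) and an isobutenyl boronate whose boron carries a pinene-derived iminodiacetate ligand as chiral auxiliary.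
4. Enabling feature: O1 (on C8a) and the benzylic C4 (on C4a) are ortho neighbours on the acylphloroglucinol ring A, so ring A unmasks as an oxadiene stabilised by the 8-acetyl group and the O5/O7 donors; C2 is a gem-dimethyl (tertiary cation) terminus, and C3 is the only stereocentre, so only one alkene face must be controlled.
5. Ring order: ring A is bought as 2',4',6'-trihydroxyacetophenone; ring B is the only ring formed, in the key step, from a quinone methide released from a Mannich base.

Key step: step 6

Assumption: the isopinocampheyl ligand of the boronate is taken to expose one alkene face, by analogy with the face-selective epoxidation of alkenyl boronates bearing this ligand; the enantiomer of the ligand that leads to the 3R adduct is used in step 6.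

**Route**

Step 1
Reactants: 1 1-(2,4,6-trihydroxyphenyl)ethanone
Product: 2 1-[4-(benzyloxy)-2,6-dihydroxyphenyl]ethanone
Conditions: BnBr (1.0 equiv), K2CO3 (1.0 equiv), DMF, 0 to 23 °C
Reagents that add atoms: benzyl bromide, BrCc1ccccc1
Why: Williamson ether synthesis in which the 4-OH, the most acidic hydroxyl and the only one not hydrogen-bonded to the ketone, should be etherified first by one equivalent of base and halide.

Step 2
Reactants: 2 1-[4-(benzyloxy)-2,6-dihydroxyphenyl]ethanone
Product: 3 1-{4-(benzyloxy)-3-[(dimethylamino)methyl]-2,6-dihydroxyphenyl}ethanone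
Conditions: 37% aq CH2O (1.0 equiv), 40% aq Me2NH (1.0 equiv), EtOH, 0 to 23 °C
Reagents that add atoms: formaldehyde, C=O; dimethylamine, CNC
Why: Phenolic Mannich reaction at the activated ring carbon ortho to a hydroxyl; C3 and C5 of 2 are equivalent, so only one mono-adduct is possible and one equivalent of each reagent should limit bis-aminomethylation.

Step 3
Reactants: 4 2,6,6-trimethylbicyclo[3.1.1]heptan-3-amine (isopinocampheylamine, its enantiomer chosen for the 3R adduct 10)
Product: 5 dibenzyl 2,2'-[(2,6,6-trimethylbicyclo[3.1.1]heptan-3-yl)azanediyl]diacetate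
Conditions: BrCH2CO2Bn (2.2 equiv), K2CO3 (2.5 equiv), MeCN, 60 °C
Reagents that add atoms: benzyl bromoacetate, BrCC(=O)OCc1ccccc1
Why: Double SN2 N-alkylation of the primary amine by the alpha-bromo ester, after which the hindered tertiary amine should not quaternise.

Step 4
Reactants: 5 dibenzyl 2,2'-[(2,6,6-trimethylbicyclo[3.1.1]heptan-3-yl)azanediyl]diacetate
Product: 6 2,2'-[(2,6,6-trimethylbicyclo[3.1.1]heptan-3-yl)azanediyl]diacetic acid
Conditions: H2 (1 atm), 10% Pd/C, EtOH, 23 °C
Reagents that add atoms: none
Why: Catalytic hydrogenolysis of the two benzyl esters should free the diacid without touching the saturated pinane skeleton.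

Step 5
Reactants: 6 2,2'-[(2,6,6-trimethylbicyclo[3.1.1]heptan-3-yl)azanediyl]diacetic acid; 7 (2-methylprop-1-en-1-yl)boronic acid
Product: 8 2-(2-methylprop-1-en-1-yl)-6-(2,6,6-trimethylbicyclo[3.1.1]heptan-3-yl)-1,3,6,2-dioxazaborocane-4,8-dione
Conditions: toluene/DMSO 10:1, reflux, Dean–Stark trap
Reagents that add atoms: none
Why: Dehydrative condensation of a boronic acid with an N-substituted iminodiacetic acid, as used for N-methyliminodiacetic acid boronates, should give the cage boronate with a dative N–B bond and tetracoordinate boron.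

Step 6
Reactants: 3 1-{4-(benzyloxy)-3-[(dimethylamino)methyl]-2,6-dihydroxyphenyl}ethanone; 8 2-(2-methylprop-1-en-1-yl)-6-(2,6,6-trimethylbicyclo[3.1.1]heptan-3-yl)-1,3,6,2-dioxazaborocane-4,8-dione
Product: 10 1-{(3R)-5-(benzyloxy)-7-hydroxy-2,2-dimethyl-3-[4,8-dioxo-6-(2,6,6-trimethylbicyclo[3.1.1]heptan-3-yl)-1,3,6,2-dioxazaborocan-2-yl]-3,4-dihydro-2H-chromen-8-yl}ethanone, via ortho-quinone methide 9 (not isolated)
Conditions: 8 (3 equiv), 1,4-dioxane, 100 °C, N2 sweep; 3 added over 6 h
Reagents that add atoms: none
Why: Proposed new method: heating 3 should expel dimethylamine by 1,4-elimination to give the ortho-quinone methide 9, a 1-oxadiene C4=C4a–C8a=O1 activated by the flanking 8-acetyl carbonyl, which should add across the C3=C2 double bond of 8 in an asynchronous inverse-electron-demand hetero-Diels–Alder reaction in which the C4–C3 bond forms ahead of the O1–C2 bond. The closest known reaction types are the [4+2] cycloadditions of acylphloroglucinol ortho-quinone methides with trisubstituted alkenes to give 2,2-dialkylchromans and the face-selective electrophilic epoxidation of alkenyl boronates carrying this pinene-derived iminodiacetate ligand; what is new is the use of such a boronate as the two-carbon partner. Ring B (the pyran) closes by this [4+2] cycloaddition, which at its polar limit is attack of C4 on C3 followed by 6-endo capture of the C2 tertiary cation by O1. The regiochemistry should follow because the gem-dimethyl carbon C2 is the cation-stabilising end and the electron-rich C3–B sigma bond of tetracoordinate boron stabilises that charge further, while a tetracoordinate boron cannot bind O1 and so cannot hand the alkenyl group to C4 with loss of boron. C3 is the only new stereocentre and its configuration depends only on which face of the alkene meets C4: the isopinocampheyl group on nitrogen sits beside the B–C3 bond across the N–B dative bond and shields one face, so C4 should add to the other and, with the appropriate ligand enantiomer, give 3R. The step needs cycloaddition to outrun self-condensation of 9 with the electron-rich ring of 3, which slow addition of 3 to excess 8 addresses, and it needs O1 rather than O5 to close the ring, which the 5-O-benzyl group secures.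

Step 7
Reactants: 10 1-{(3R)-5-(benzyloxy)-7-hydroxy-2,2-dimethyl-3-[4,8-dioxo-6-(2,6,6-trimethylbicyclo[3.1.1]heptan-3-yl)-1,3,6,2-dioxazaborocan-2-yl]-3,4-dihydro-2H-chromen-8-yl}ethanone
Product: 11 1-[(3R)-5-(benzyloxy)-3,7-dihydroxy-2,2-dimethyl-3,4-dihydro-2H-chromen-8-yl]ethanone
Conditions: 30% aq H2O2 (5 equiv), 1 M aq NaOH (3 equiv, added last), THF, 0 °C, 30 min
Reagents that add atoms: hydrogen peroxide, OO
Why: Organoborane oxidation in which hydroxide cleaves the iminodiacetate ligand, hydroperoxide adds to boron and C3 migrates from boron to oxygen with retention, so the 3R C–B bond should become the 3R C–OH bond as in the hydroboration–oxidation of flav-2-enes to flavan-3-ols, while low temperature and short contact should spare the hydroxyaryl ketone from Dakin oxidation.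

Step 8
Reactants: 11 1-[(3R)-5-(benzyloxy)-3,7-dihydroxy-2,2-dimethyl-3,4-dihydro-2H-chromen-8-yl]ethanone
Product: 12 1-[(3R)-3,5,7-trihydroxy-2,2-dimethyl-3,4-dihydro-2H-chromen-8-yl]ethanone
Conditions: H2 (1 atm), 10% Pd/C, EtOAc, 23 °C
Reagents that add atoms: none
Why: Catalytic hydrogenolysis of the aryl benzyl ether, run before any alkene is present, should leave the chelated aryl ketone and the C3 stereocentre untouched.

Step 9
Reactants: 12 1-[(3R)-3,5,7-trihydroxy-2,2-dimethyl-3,4-dihydro-2H-chromen-8-yl]ethanone; 13 (2E)-1-bromo-3,7-dimethylocta-2,6-diene (geranyl bromide)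
Product: 14 1-[(3R)-5-{[(2E)-3,7-dimethylocta-2,6-dien-1-yl]oxy}-3,7-dihydroxy-2,2-dimethyl-3,4-dihydro-2H-chromen-8-yl]ethanone
Conditions: 13 (1.05 equiv), K2CO3 (1.1 equiv), acetone, 23 to 40 °C
Reagents that add atoms: none
Why: Williamson etherification in which the 5-OH (para to the acetyl, not chelated) is far more acidic and accessible than the 7-OH held in a hydrogen bond to the ketone or the secondary 3-OH, and SN2 attack at the primary allylic carbon should keep the E geometry.

**Compound list**
1 | 1-(2,4,6-trihydroxyphenyl)ethanone | CC(=O)c1c(O)cc(O)cc1O | starting material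
2 | 1-[4-(benzyloxy)-2,6-dihydroxyphenyl]ethanone | CC(=O)c1c(O)cc(OCc2ccccc2)cc1O | intermediate
3 | 1-{4-(benzyloxy)-3-[(dimethylamino)methyl]-2,6-dihydroxyphenyl}ethanone | CC(=O)c1c(O)cc(OCc2ccccc2)c(CN(C)C)c1O | intermediate
4 | 2,6,6-trimethylbicyclo[3.1.1]heptan-3-amine (isopinocampheylamine, one enantiomer; configuration of the isopinocampheyl group not encoded in the SMILES of 4–6, 8 and 10) | NC1CC2CC(C1C)C2(C)C | starting material
5 | dibenzyl 2,2'-[(2,6,6-trimethylbicyclo[3.1.1]heptan-3-yl)azanediyl]diacetate | O=C(CN(CC(=O)OCc1ccccc1)C1CC2CC(C1C)C2(C)C)OCc1ccccc1 | intermediate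
6 | 2,2'-[(2,6,6-trimethylbicyclo[3.1.1]heptan-3-yl)azanediyl]diacetic acid | OC(=O)CN(CC(=O)O)C1CC2CC(C1C)C2(C)C | intermediate
7 | (2-methylprop-1-en-1-yl)boronic acid | CC(C)=CB(O)O | starting material
8 | 2-(2-methylprop-1-en-1-yl)-6-(2,6,6-trimethylbicyclo[3.1.1]heptan-3-yl)-1,3,6,2-dioxazaborocane-4,8-dione | CC(C)=C[B-]12OC(=O)C[N+]1(CC(=O)O2)C1CC2CC(C1C)C2(C)C | intermediate
9 | 2-acetyl-5-(benzyloxy)-3-hydroxy-6-methylidenecyclohexa-2,4-dien-1-one | CC(=O)C1=C(O)C=C(OCc2ccccc2)C(=C)C1=O | intermediate
10 | 1-{(3R)-5-(benzyloxy)-7-hydroxy-2,2-dimethyl-3-[4,8-dioxo-6-(2,6,6-trimethylbicyclo[3.1.1]heptan-3-yl)-1,3,6,2-dioxazaborocan-2-yl]-3,4-dihydro-2H-chromen-8-yl}ethanone | CC(=O)c1c(O)cc(OCc3ccccc3)c2c1OC(C)(C)[C@H]([B-]34OC(=O)C[N+]3(CC(=O)O4)C3CC4CC(C3C)C4(C)C)C2 | intermediate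
11 | 1-[(3R)-5-(benzyloxy)-3,7-dihydroxy-2,2-dimethyl-3,4-dihydro-2H-chromen-8-yl]ethanone | CC(=O)c1c(O)cc(OCc3ccccc3)c2c1OC(C)(C)[C@H](O)C2 | intermediate
12 | 1-[(3R)-3,5,7-trihydroxy-2,2-dimethyl-3,4-dihydro-2H-chromen-8-yl]ethanone | CC(=O)c1c(O)cc(O)c2c1OC(C)(C)[C@H](O)C2 | intermediate
13 | (2E)-1-bromo-3,7-dimethylocta-2,6-diene | BrC/C=C(\C)CCC=C(C)C | starting material
14 | 1-[(3R)-5-{[(2E)-3,7-dimethylocta-2,6-dien-1-yl]oxy}-3,7-dihydroxy-2,2-dimethyl-3,4-dihydro-2H-chromen-8-yl]ethanone | CC(=O)c1c(O)cc(OC/C=C(\C)CCC=C(C)C)c2c1OC(C)(C)[C@H](O)C2 | target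

**Step count and risks**
Total steps: 9. Longest linear sequence: 7 steps (4 → 5 → 6 → 8 → 10 → 11 → 12 → 14); the branch from 1 is 6 steps.

Steps most likely to fail:

1. Step 6 (Proposed new method). What may go wrong: self-condensation of the quinone methide with the electron-rich ring of unreacted Mannich base to methylene-bridged dimers, too slow a reaction of the hindered alkenyl boronate, an ene-type pathway in place of ring closure, or poor facial selectivity. Fallback with known chemistry: set out from 2 and condense it with 3-methylbut-2-enal (ethylenediammonium diacetate cat., xylene, reflux), the standard phenol–enal chromene annulation, to give the 2H-chromene 1-[5-(benzyloxy)-7-hydroxy-2,2-dimethyl-2H-chromen-8-yl]ethanone F1 as the only regioisomer because 2 is symmetrical. Jacobsen epoxidation of this 2,2-dimethylchromene with [(R,R)-N,N'-bis(3,5-di-tert-butylsalicylidene)-1,2-cyclohexanediaminato]manganese chloride (5 mol %), mCPBA and N-methylmorpholine N-oxide in CH2Cl2 at −78 °C should give the epoxide 1-[(3R,4R)-5-(benzyloxy)-3,4-epoxy-7-hydroxy-2,2-dimethyl-3,4-dihydro-2H-chromen-8-yl]ethanone F2, which is taken on crude. Hydrogenolysis (H2, 10% Pd/C, EtOAc) should cleave the benzylic C4–O bond and the benzyl ether in one operation with C3 untouched, and the route is rejoined at 12.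

2. Step 7. What may go wrong: anti beta-elimination of the boron "ate" complex across C3–C2 with expulsion of the O1 phenoxide (ring opening), or Dakin-type oxidation of the hydroxyaryl ketone. Fallback: set out from 10 and drive that elimination on purpose (1 M aq NaOH, THF, 23 °C, no peroxide) to the C-prenyl phenol 1-[4-(benzyloxy)-2,6-dihydroxy-3-(3-methylbut-2-en-1-yl)phenyl]ethanone F3. Oxidative cyclisation with DDQ (2,3-dichloro-5,6-dicyano-1,4-benzoquinone, benzene, reflux) should give the chromene F1, which is carried through the Jacobsen epoxidation to F2 and the hydrogenolysis described above, rejoining the route at 12.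

3. Step 9. What may go wrong: competing C-alkylation at C6 between the two oxygens and over-alkylation at the chelated 7-OH. Fallback: set out from 12 and form the ether by Mitsunobu reaction with geraniol (PPh3, DIAD, THF, 0 °C), in which only the most acidic hydroxyl acts as the nucleophile under neutral conditions and no ambident phenoxide is present, arriving at 14 (no new compound, F0).

**Further compounds**
F1 | step 6 | 1-[5-(benzyloxy)-7-hydroxy-2,2-dimethyl-2H-chromen-8-yl]ethanone | CC(=O)c1c(O)cc(OCc3ccccc3)c2c1OC(C)(C)C=C2
F2 | step 6 | 1-[(3R,4R)-5-(benzyloxy)-3,4-epoxy-7-hydroxy-2,2-dimethyl-3,4-dihydro-2H-chromen-8-yl]ethanone | CC(=O)c1c(O)cc(OCc3ccccc3)c2c1OC(C)(C)[C@@H]3O[C@H]23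
F3 | step 7 | 1-[4-(benzyloxy)-2,6-dihydroxy-3-(3-methylbut-2-en-1-yl)phenyl]ethanone | CC(=O)c1c(O)cc(OCc2ccccc2)c(CC=C(C)C)c1O
F0 | step 9 | none | none
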